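The readings were generated by integration for an exercise.

- I started from how slow the delta run was: in 8.00 h it turned 5.8% of its Q into E.

the same everywhere: Z 0.79 mM (held); G 0.72 mM
- delta: Q 30 mM; run made earlier
- flask: Q 20 mM; time 3.0 d

- delta (time / h: E / %): 0.417: 0.1; 1.00: 0.4; 2.00: 1.6; 3.00: 1.9; 4.00: 3.2; 6.00: 4.1; 8.00: 5.8

(standard deviation of a reading: 0.3 percentage points)

- the numbers in the tables scatter by 0.3 percentage points (one standard deviation)
- at the start none of Z is in solution

1. E at 3.0 d, in percent of the Q charged
2. the change that raises the amount of E at 3.0 d, in percent of the Q charged most ("none" if none brings more than 2 percentage points) (north-east / south / south-east / none)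
3. amount of E at 3.0 d, in percent of the Q charged, after south-east

- north-east: doubling the saturation concentration of Z, all else as stated
- south: doubling the amount of G, all else as stated
- south-east: doubling the transfer coefficient of Z, all else as stated

- I replaced that curve by its mean and defined the pace p, the fraction of the Q charged that goes to E per hour, as last reading over its time: 0.00725 h⁻¹.
- To check the error of that mean, I took the slope after 2.00 h, which gave 0.00700 h⁻¹, close to p.
- For the bound from above I took E as zero order in Q and carried the delta run's rate in mM over to the flask, and that reckoning gave 78.3% in 3.0 d.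
- For the bound from below I took E as first order in Q, so p held as a rate constant and gave 40.7%.
- Both bounds assumed that G kept working as charged, and with the delta run ending at 5.8% I could not tighten them further by hand.
- The forecast gave 45%, inside my bracket, with 47% after south-east, and chose south: “south is the safer pick”.
- The flask gave 26.8%, below my lower bound; the best change was north-east, and south-east gave 30.8%.

    D → X (k = 0.0460 h⁻¹)
    G + E → GE (k = 13.0 M⁻¹ h⁻¹)
    Z ⇌ D, rate k3*(csat - [D]) (kL = 0.450 h⁻¹)
    Q + D + G → G + E (k = 65000 M⁻² h⁻¹)
    2 Q → J (k = 0.470 M⁻¹ h⁻¹)

- Divided by p, this flask's E was 37.0 h of work, about half of 3.0 d. The larger of the two proven effects was the loss of G + E to GE: without it this flask reached 52.4% of E instead of 26.8%, and at 3.00 d it held, of the catalyst charged, G 2.35% against GE 97.7%. For a neighbour flask charged with 2.9 mM of G I scaled p in proportion to G, to 0.0292 h⁻¹, and at that pace its 33.5% of E was 11.5 h of work.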